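Follow one ratio through this flask: the rate of left-handed product over the rate of right-handed product.

| flask | left-handed substrate | right-handed substrate | solid reagent | precatalyst | remark | time |
|---|---|---|---|---|---|---|
| summer | 0.050 M | 0.050 M | 0.10 M | 25 µM | run made earlier |  |
| winter | 0.050 M | 0.050 M | 0.10 M | 100 µM | run made earlier |  |
| flask | 0.050 M | 0.050 M | 0.100 M | 50 µM |  | 2.0 min |

- summer (time / min: left-handed product / %, right-handed product / %): 0.333: 4.6, 2.3; 0.833: 18.6, 7.8; 1.50: 27.1, 12.6; 2.50: 41.0, 23.0
- winter (time / min: left-handed product / %, right-handed product / %): 0.200: 2.5, 2.5; 0.417: 6.9, 3.1; 1.00: 19.4, 9.6; 2.50: 41.5, 23.3

(standard deviation of a reading: 1 percentage point)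

* left-handed product and right-handed product together, in percent of the left-handed substrate and right-handed substrate charged together, at 2.0 min
* excess of left-handed product over right-handed product in the product at 2.0 min
* whether the exchange between left-handed substrate and right-handed substrate keeps pace with the reaction: how far the product's excess at 2.0 min gets from its value without exchange to its value with instant exchange (above 80% keeps pace, below 20% hardly takes part, else lags behind)

- partner is single-handed; left-handed substrate and right-handed substrate are mirror images of each other, charged as a racemate, each of them at the stated concentration
- solid, in amounts per volume of the solution: solid reagent
- reactions considered so far: partner + left-handed substrate -> left-handed product; partner + right-handed substrate -> right-handed product; left-handed substrate + racemization catalyst <-> right-handed substrate + racemization catalyst; precatalyst -> racemization catalyst; solid reagent <-> partner; racemization catalyst -> spent catalyst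
- at the start none of the solid reagent is in solution
- an excess is the difference of the two amounts in percent of their sum
- an excess is below zero if the other one leads
- the handed part of partner does not stay in what it makes, so the products of the two hands are mirror images too

Both hands react with the same partner, so c(partner) cancels, and the ratio is s times c(left-handed substrate)/c(right-handed substrate). The winter run, at its last reading, gives 2.82 for s, the selectivity factor: the logarithm of the fraction of left-handed substrate left over the logarithm of the fraction of right-handed substrate left. The summer run, with 25 µM of precatalyst against 100 µM, reads 2.78, so I judge that the exchange hardly takes part.

At the start, left-handed product forms 2.82 times faster than right-handed product, and what forms has an excess of 47.7%. Each substrate's factor in the ratio falls as that substrate is used, while c(partner) stays out of the ratio. By 2.50 min in the winter run the factors are 0.170 for left and 0.534 for right, so the ratio has sunk to 0.899. The accumulated product therefore stands at an excess of only 28.1%. For 2.0 min I take the mean of the summer readings at 1.50 min and 2.50 min: 51.9% of product, with an excess of 31.3%.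

The forecast says 52% and 32.5%, a little above my excess, and that the exchange hardly takes part, on the ground that “two runs differ fourfold in precatalyst yet match closely”.

The flask gives 54.5% of product with an excess of 32.1%, and the exchange hardly takes part, getting 0.79% of the way.

    partner + left-handed substrate → left-handed product (k = 1.40 M⁻¹ s⁻¹)
    partner + right-handed substrate → right-handed product (k = 0.510 M⁻¹ s⁻¹)
    left-handed substrate + racemization catalyst ⇌ right-handed substrate + racemization catalyst, rate k3*[racemization catalyst]*[left-handed substrate] forward; the back reaction follows from the equilibrium constant (k = 190 M⁻¹ s⁻¹)
    precatalyst → racemization catalyst (k = 0.0250 s⁻¹)
    solid reagent ⇌ partner, rate k5*(cs5 - [partner]) while solid is left; crystals form when [partner] > cs5 (solubility = 17.0 mM, k = 0.0570 s⁻¹)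
    racemization catalyst → spent catalyst (k = 0.620 s⁻¹)

The exchange makes no difference to the excess, while by 1.00 min spent catalyst holds 76.7% of the catalyst charged. In this flask 63% of the right-handed substrate is left, and raised to the power s that gives 26.9% for the left-handed substrate, which stands at 28%. In the neighbour flask charged with 0.025 M of solid reagent, 85% of right-handed substrate left gives 63.2%, and that flask holds 65% of its left-handed substrate.

The earlier runs and the new flask are calculated with made-up constants; noise was put on by code.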